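**Plan**
- Retrosynthesis: the depside ester C(=O)–O bond between ring A and ring B is cut first, then the C3–CHO bond of ring A, then the two ring A bonds C3–C4 and C5–C6.
- Enabling feature: in ring A, C6 (CH3), C1 (carboxyl), C2 (OH) and C3 (later CHO) are C6, C5, C4 and C3 of a 4-oxygenated 6-methyl-2-pyrone-5-carboxylate; only C4 (OMe) and C5 (H) are missing, and these are the two carbons of 1,1-dimethoxyethene.
- Forward: diethyl 3-oxopentanedioate is C-acetylated, lactonised to the 4-hydroxy-2-pyrone and O-benzylated; cycloaddition with the ketene acetal across pyrone C3/C6, then loss of CO2 and methanol, gives ring A as a benzoate.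
- Debenzylation, ortho-formylation at C3 and ester hydrolysis give the ring A acid; it is esterified with the 4-OH of the ring B benzyl ester, and hydrogenolysis of that benzyl ester ends the route.
- Stereochemistry: the target has no stereocentre; the two bridgehead centres of the cycloadduct are racemic and disappear on aromatisation.

Key step: step 5

Remark: ring B is taken from purchasable 2,4-dihydroxy-3,6-dimethylbenzoic acid and carried as its benzyl ester, because a hydrogenolysable ester can be removed at the end without touching the aryl ester link.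

**Route**

Step 1
Reactants: 1 diethyl 3-oxopentanedioate; 2 acetyl chloride
Product: 3 diethyl 2-acetyl-3-oxopentanedioate
Conditions: MgCl2, pyridine, CH2Cl2, 0 °C; then 2, 0 °C → rt; dilute HCl work-up
Reagents that add atoms: none
Why: Magnesium-mediated soft-enolisation C-acylation of a β-keto ester, in which the chelated magnesium enolate formed with MgCl2/pyridine is acetylated on carbon at the activated methylene and the chelated product resists a second acylation.

Step 2
Reactants: 3 diethyl 2-acetyl-3-oxopentanedioate
Product: 4 ethyl 4-hydroxy-6-methyl-2-oxo-2H-pyran-5-carboxylate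
Conditions: conc. H2SO4, 0 °C → rt; poured onto ice
Reagents that add atoms: none
Why: Acid-promoted lactonisation, in which the enol oxygen of the acetyl group attacks the remote ester carbonyl (6-exo-trig acyl substitution, loss of ethanol) and the product settles as the hydrogen-bonded 4-hydroxy-2-pyrone.

Step 3
Reactants: 4 ethyl 4-hydroxy-6-methyl-2-oxo-2H-pyran-5-carboxylate
Product: 5 ethyl 4-(benzyloxy)-6-methyl-2-oxo-2H-pyran-5-carboxylate
Conditions: BnOH, PPh3, DIAD, THF, 0 °C → rt
Reagents that add atoms: benzyl alcohol, OCc1ccccc1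
Why: Mitsunobu alkylation of the acidic vinylogous carboxylic acid (pKa about 5) should place the benzyl group on O4 under neutral conditions and avoid the C3-benzylation that accompanies base and benzyl halide.

Step 4
Reactants: 6 bromoacetaldehyde dimethyl acetal (2-bromo-1,1-dimethoxyethane)
Product: 7 1,1-dimethoxyethene
Conditions: KOtBu, tetraglyme, 100 °C; fractional distillation of the product (bp about 89 °C)
Reagents that add atoms: none
Why: E2 dehydrobromination of the β-bromo acetal by a hindered alkoxide is the classical ketene acetal synthesis, and tert-butoxide is too bulky to substitute the primary bromide.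

Step 5
Reactants: 5 ethyl 4-(benzyloxy)-6-methyl-2-oxo-2H-pyran-5-carboxylate; 7 1,1-dimethoxyethene
Product: 10 ethyl 2-(benzyloxy)-4-methoxy-6-methylbenzoate, via bridged lactone cycloadduct 8 (not isolated), via dimethoxycyclohexadiene ester 9 (not isolated)
Conditions: 7 (5 equiv), toluene, sealed tube, 135 °C
Reagents that add atoms: none
Why: The electron-rich CH2 terminus of ketene acetal 7 attacks C6 of pyrone 5, the carbon β to the 5-ester and δ to the lactone carbonyl, and the developing dimethoxycarbenium carbon is captured by C3, the α-carbon of the lactone dienolate, in a concerted but asynchronous inverse-electron-demand Diels–Alder reaction or, in its stepwise limit, a Michael addition followed by 6-(enolendo)-exo-trig collapse of the zwitterion. Bridged lactone 8 then loses CO2 by retro-[4+2] reaction and the 4,4-dimethoxycyclohexadiene 9 eliminates methanol thermally to the benzene, which is the known 2-pyrone carboxylate/ketene acetal route to alkoxybenzoates. The six-membered carbocycle is thus closed by intermolecular [4+2] cycloaddition across pyrone C3 and C6, forming the bonds C6–CH2 and C3–C(OMe)2. The two bridgehead stereocentres of 8 arise as a racemate and vanish on aromatisation, so no stereocontrol is required. The selectivity needed is regiochemical (acetal carbon next to pyrone C3, CH2 next to C6) and is secured by the 5-ester and the lactone carbonyl, which make C6 the only electrophilic diene terminus and C3 the nucleophilic one. The 4-benzyloxy donor makes the diene less reactive than the usual cases, which is answered by excess 7 in a sealed tube at 135 °C.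

Step 6
Reactants: 10 ethyl 2-(benzyloxy)-4-methoxy-6-methylbenzoate
Product: 11 ethyl 2-hydroxy-4-methoxy-6-methylbenzoate
Conditions: H2 (1 atm), Pd/C (10%), EtOAc, rt
Reagents that add atoms: none
Why: Hydrogenolysis of the benzyl aryl ether over palladium on carbon should free the phenol while the ester, methoxy and methyl groups stay inert.

Step 7
Reactants: 11 ethyl 2-hydroxy-4-methoxy-6-methylbenzoate
Product: 13 ethyl 3-formyl-2-hydroxy-4-methoxy-6-methylbenzoate, via hydroxymethyl phenol 12 (not isolated)
Conditions: MgCl2 (anhydrous), Et3N, (CH2O)n, MeCN, reflux; then 1 M HCl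
Reagents that add atoms: paraformaldehyde (formaldehyde unit), C=O
Why: Magnesium-mediated ortho-formylation (Casnati–Skattebøl reaction), in which the magnesium phenoxide delivers coordinated formaldehyde only to the carbon ortho to the phenol oxygen, here C3 because C1 is substituted, and the hydroxymethyl intermediate 12 is oxidised to the aldehyde by hydride transfer to a second formaldehyde.

Step 8
Reactants: 13 ethyl 3-formyl-2-hydroxy-4-methoxy-6-methylbenzoate
Product: 14 3-formyl-2-hydroxy-4-methoxy-6-methylbenzoic acid
Conditions: KOH, H2O/DMSO, 70 °C, N2; then 1 M HCl, 0 °C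
Reagents that add atoms: potassium hydroxide, [K+].[OH-]
Why: Saponification (acyl–oxygen cleavage) by hydroxide in aqueous DMSO should open the doubly ortho-substituted ester while the non-enolisable aldehyde is masked as the vinylogous carboxylate of the phenoxide, and cold acidification should avoid decarboxylation.

Step 9
Reactants: 15 2,4-dihydroxy-3,6-dimethylbenzoic acid
Product: 16 benzyl 2,4-dihydroxy-3,6-dimethylbenzoate
Conditions: BnBr, KHCO3, DMF, rt
Reagents that add atoms: benzyl bromide, BrCc1ccccc1
Why: SN2 O-alkylation of the carboxylate, since KHCO3 deprotonates only the carboxylic acid and benzyl bromide therefore gives the benzyl ester with both phenols left free.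

Step 10
Reactants: 14 3-formyl-2-hydroxy-4-methoxy-6-methylbenzoic acid; 16 benzyl 2,4-dihydroxy-3,6-dimethylbenzoate
Product: 17 benzyl 4-[(3-formyl-2-hydroxy-4-methoxy-6-methylbenzoyl)oxy]-2-hydroxy-3,6-dimethylbenzoate
Conditions: DCC, toluene, rt
Reagents that add atoms: none
Why: Carbodiimide (Steglich-type) esterification as used for depsides, in which the activated acid acylates the 4-OH of 16 while the 2-OH of 16 and the 2-OH of 14 are hydrogen-bonded to ortho carbonyl groups and flanked by substituents.

Step 11
Reactants: 17 benzyl 4-[(3-formyl-2-hydroxy-4-methoxy-6-methylbenzoyl)oxy]-2-hydroxy-3,6-dimethylbenzoate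
Product: 18 baeomycesic acid
Conditions: H2 (1 atm), Pd/C (10%), EtOAc, rt; stopped after uptake of 1 equiv H2
Reagents that add atoms: none
Why: Hydrogenolysis of the benzyl ester, which should be much faster than reduction of the hydrogen-bonded salicylaldehyde carbonyl and leaves the non-benzylic aryl ester link intact.

**Compound list**
1 | diethyl 3-oxopentanedioate | CCOC(=O)CC(=O)CC(=O)OCC | starting material
2 | acetyl chloride | CC(=O)Cl | starting material
3 | diethyl 2-acetyl-3-oxopentanedioate | CCOC(=O)CC(=O)C(C(C)=O)C(=O)OCC | intermediate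
4 | ethyl 4-hydroxy-6-methyl-2-oxo-2H-pyran-5-carboxylate | CCOC(=O)C1=C(C)OC(=O)C=C1O | intermediate
5 | ethyl 4-(benzyloxy)-6-methyl-2-oxo-2H-pyran-5-carboxylate | CCOC(=O)C1=C(C)OC(=O)C=C1OCc1ccccc1 | intermediate
6 | bromoacetaldehyde dimethyl acetal (2-bromo-1,1-dimethoxyethane) | COC(CBr)OC | starting material
7 | 1,1-dimethoxyethene | C=C(OC)OC | intermediate
8 | ethyl 5-(benzyloxy)-8,8-dimethoxy-1-methyl-3-oxo-2-oxabicyclo[2.2.2]oct-5-ene-6-carboxylate (bridged lactone cycloadduct; racemate, one enantiomer drawn; not isolated) | CCOC(=O)C1=C(OCc2ccccc2)[C@@H]3C(=O)O[C@@]1(C)CC3(OC)OC | intermediate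
9 | ethyl 6-(benzyloxy)-4,4-dimethoxy-2-methylcyclohexa-1,5-diene-1-carboxylate (not isolated) | CCOC(=O)C1=C(C)CC(OC)(OC)C=C1OCc1ccccc1 | intermediate
10 | ethyl 2-(benzyloxy)-4-methoxy-6-methylbenzoate | CCOC(=O)c1c(C)cc(OC)cc1OCc1ccccc1 | intermediate
11 | ethyl 2-hydroxy-4-methoxy-6-methylbenzoate | CCOC(=O)c1c(C)cc(OC)cc1O | intermediate
12 | ethyl 2-hydroxy-3-(hydroxymethyl)-4-methoxy-6-methylbenzoate (formed as its magnesium alkoxide; not isolated) | CCOC(=O)c1c(C)cc(OC)c(CO)c1O | intermediate
13 | ethyl 3-formyl-2-hydroxy-4-methoxy-6-methylbenzoate | CCOC(=O)c1c(C)cc(OC)c(C=O)c1O | intermediate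
14 | 3-formyl-2-hydroxy-4-methoxy-6-methylbenzoic acid | COc1cc(C)c(C(=O)O)c(O)c1C=O | intermediate
15 | 2,4-dihydroxy-3,6-dimethylbenzoic acid | Cc1cc(O)c(C)c(O)c1C(=O)O | starting material
16 | benzyl 2,4-dihydroxy-3,6-dimethylbenzoate | Cc1cc(O)c(C)c(O)c1C(=O)OCc1ccccc1 | intermediate
17 | benzyl 4-[(3-formyl-2-hydroxy-4-methoxy-6-methylbenzoyl)oxy]-2-hydroxy-3,6-dimethylbenzoate | COc1cc(C)c(C(=O)Oc2cc(C)c(C(=O)OCc3ccccc3)c(O)c2C)c(O)c1C=O | intermediate
18 | baeomycesic acid, 4-[(3-formyl-2-hydroxy-4-methoxy-6-methylbenzoyl)oxy]-2-hydroxy-3,6-dimethylbenzoic acid | COc1cc(C)c(C(=O)Oc2cc(C)c(C(=O)O)c(O)c2C)c(O)c1C=O | target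

**Count**
Total steps: 11 (steps 4 and 9 are side branches).
Longest linear sequence: 9 steps (1, 2, 3, 5, 6, 7, 8, 10, 11).

**Steps most likely to fail**

Step 5. The 4-benzyloxy donor raises the LUMO of the diene, so the cycloaddition may be slow enough for oligomerisation of the ketene acetal to outrun adduct formation. The fallback sets out from 5 and uses a removable halogen as an extra activating group.
- NBS in MeCN at rt should brominate the nucleophilic C3 to give ethyl 4-(benzyloxy)-3-bromo-6-methyl-2-oxo-2H-pyran-5-carboxylate F1; 3-bromo-2-pyrones are established, more reactive Diels–Alder dienes.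
- Heating F1 with 7 in toluene should lead through ethyl 5-(benzyloxy)-4-bromo-8,8-dimethoxy-1-methyl-3-oxo-2-oxabicyclo[2.2.2]oct-5-ene-6-carboxylate F2 and, after loss of CO2, ethyl 6-(benzyloxy)-5-bromo-4,4-dimethoxy-2-methylcyclohexa-1,5-diene-1-carboxylate F3 to ethyl 2-(benzyloxy)-3-bromo-4-methoxy-6-methylbenzoate F4 by loss of methanol.
- H2 over Pd/C with Et3N in EtOH should then remove bromine and benzyl together, and the fallback comes back to the route at 11.

Step 7. The phenoxide is held in a chelate with the neighbouring ester, so the formylation may stall, or it may leak to C5 if a non-chelated electrophilic pathway takes over. The fallback sets out from 11 and brings in the formyl carbon by sigmatropic rearrangement.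
- Allyl bromide and K2CO3 in DMF should give ethyl 2-(allyloxy)-4-methoxy-6-methylbenzoate F5.
- Claisen rearrangement in N,N-diethylaniline at 190 °C can only go to C3, the single free ortho position, and should give ethyl 3-allyl-2-hydroxy-4-methoxy-6-methylbenzoate F6.
- RuHCl(CO)(PPh3)3 (catalytic) in toluene at 80 °C should move the double bond into conjugation to give ethyl 2-hydroxy-4-methoxy-6-methyl-3-[(E)-prop-1-en-1-yl]benzoate F7.
- Ozonolysis (O3, CH2Cl2/MeOH, −78 °C; then Me2S) should cleave the propenyl group to the aldehyde, and the fallback comes back to the route at 13.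

Step 8. Hydrolysis of the doubly ortho-substituted ester may be slow under conditions the aldehyde tolerates, and the electron-rich salicylic acid may decarboxylate during acidification. The fallback sets out from 11 and moves the hydrolysis ahead of the formylation, so that the formyl acid is finally released by neutral hydrogenolysis.
- KOH in H2O/DMSO at 90 °C followed by cold acidification should give 2-hydroxy-4-methoxy-6-methylbenzoic acid F8.
- BnBr and KHCO3 in DMF should give benzyl 2-hydroxy-4-methoxy-6-methylbenzoate F9.
- MgCl2, Et3N and paraformaldehyde in refluxing MeCN should lead through benzyl 2-hydroxy-3-(hydroxymethyl)-4-methoxy-6-methylbenzoate F10 to benzyl 3-formyl-2-hydroxy-4-methoxy-6-methylbenzoate F11.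
- H2 over Pd/C in EtOAc at rt should remove the benzyl ester, and the fallback comes back to the route at 14.

**Further compounds**
F1 | step 5 | ethyl 4-(benzyloxy)-3-bromo-6-methyl-2-oxo-2H-pyran-5-carboxylate | CCOC(=O)C1=C(C)OC(=O)C(Br)=C1OCc1ccccc1
F2 | step 5 | ethyl 5-(benzyloxy)-4-bromo-8,8-dimethoxy-1-methyl-3-oxo-2-oxabicyclo[2.2.2]oct-5-ene-6-carboxylate (racemate, one enantiomer drawn; not isolated) | CCOC(=O)C1=C(OCc2ccccc2)[C@]3(Br)C(=O)O[C@@]1(C)CC3(OC)OC
F3 | step 5 | ethyl 6-(benzyloxy)-5-bromo-4,4-dimethoxy-2-methylcyclohexa-1,5-diene-1-carboxylate (not isolated) | CCOC(=O)C1=C(C)CC(OC)(OC)C(Br)=C1OCc1ccccc1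
F4 | step 5 | ethyl 2-(benzyloxy)-3-bromo-4-methoxy-6-methylbenzoate | CCOC(=O)c1c(C)cc(OC)c(Br)c1OCc1ccccc1
F5 | step 7 | ethyl 2-(allyloxy)-4-methoxy-6-methylbenzoate | CCOC(=O)c1c(C)cc(OC)cc1OCC=C
F6 | step 7 | ethyl 3-allyl-2-hydroxy-4-methoxy-6-methylbenzoate | CCOC(=O)c1c(C)cc(OC)c(CC=C)c1O
F7 | step 7 | ethyl 2-hydroxy-4-methoxy-6-methyl-3-[(E)-prop-1-en-1-yl]benzoate | CCOC(=O)c1c(C)cc(OC)c(/C=C/C)c1O
F8 | step 8 | 2-hydroxy-4-methoxy-6-methylbenzoic acid | COc1cc(C)c(C(=O)O)c(O)c1
F9 | step 8 | benzyl 2-hydroxy-4-methoxy-6-methylbenzoate | COc1cc(C)c(C(=O)OCc2ccccc2)c(O)c1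
F10 | step 8 | benzyl 2-hydroxy-3-(hydroxymethyl)-4-methoxy-6-methylbenzoate (not isolated) | COc1cc(C)c(C(=O)OCc2ccccc2)c(O)c1CO
F11 | step 8 | benzyl 3-formyl-2-hydroxy-4-methoxy-6-methylbenzoate | COc1cc(C)c(C(=O)OCc2ccccc2)c(O)c1C=O
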